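**Plan**

- Cuts: the Z-hydroxyenone at the acyl C–CH= bond; the cyclopentane at the bond between its two adjacent quaternary carbons; the chain enone at C(=O)–CH=; the 2H-chromene at O1–C8a and C4–C4a.
- Enabling feature: in the cyclopentane, the carbon bearing CH3 and the CH2C(=O) arm is β to the chain ketone, and its neighbour bearing CH3 and the acyl group is α to a carbonyl. This is a 1,5-dicarbonyl (Michael adduct) pattern.
- Forward order: the pyran ring of the chromene closes first (Sonogashira coupling, semihydrogenation, Pd-catalysed C–O coupling). The side chain is joined by Nozaki–Hiyama–Kishi coupling, the cyclopentane closes by the Michael addition, and the hydroxyenone is attached last.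
- Stereochemistry: chromene C2 is the carbinol carbon of (R)-citramalic acid, none of whose four bonds is broken. The two ring centres (1S,2S, methyls cis) are set together in the key step by a chiral aminothiourea. The E-enone comes from syn-carboalumination and the Z-enone from syn-hydrogenation.

Key step: step 19

Remark: compounds 21 to 26 are carried as epimer mixtures at the methyl-bearing side-chain carbon (25 also at its secondary carbinol), a centre the enamine of step 19 erases; the catalyst enantiomer leading to the (1S,2S) ring would be fixed in a trial, both being commercially available.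

**Route**

Step 1
Reactants: 1 (R)-citramalic acid
Product: 2 2-[(4R)-2,2,4-trimethyl-5-oxo-1,3-dioxolan-4-yl]acetic acid
Conditions: Me2C(OMe)2, TsOH·H2O (cat.), CH2Cl2, rt
Reagents that add atoms: 2,2-dimethoxypropane, COC(C)(C)OC
Why: Acid-catalysed transacetalisation should close the five-membered dioxolanone on the α-hydroxy acid unit in preference to the six-membered alternative, leaving the CH2CO2H arm free and the stereocentre untouched.

Step 2
Reactants: 2 2-[(4R)-2,2,4-trimethyl-5-oxo-1,3-dioxolan-4-yl]acetic acid
Product: 4 (3R)-3-hydroxy-3-methyloxolan-2-one, via hydroxyethyl dioxolanone 3 (not isolated)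
Conditions: BH3·THF, THF, 0 °C to rt; MeOH; then TsOH·H2O (cat.), CH2Cl2, rt
Reagents that add atoms: none
Why: Borane reduction is chemoselective for the free carboxylic acid over the dioxolanone ester, and acid-catalysed translactonisation of 3 then expels acetone to give the γ-lactone with the tertiary carbinol unchanged.

Step 3
Reactants: 4 (3R)-3-hydroxy-3-methyloxolan-2-one
Product: 5 (3R)-3-methyloxolane-2,3-diol (anomer mixture)
Conditions: i-Bu2AlH (2.2 equiv), CH2Cl2, −78 °C; aq. potassium sodium tartrate
Reagents that add atoms: none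
Why: Low-temperature i-Bu2AlH reduction of a γ-lactone should stop at the aluminium hemiacetal, released as the lactol on work-up, one equivalent of hydride being consumed by the free hydroxyl.

Step 4
Reactants: 5 (3R)-3-methyloxolane-2,3-diol
Product: 6 (3R)-3-methylpent-4-yne-1,3-diol
Conditions: dimethyl (1-diazo-2-oxopropyl)phosphonate, K2CO3, MeOH, 0 °C to rt
Reagents that add atoms: dimethyl (1-diazo-2-oxopropyl)phosphonate, CC(=O)C(=[N+]=[N-])P(=O)(OC)OC
Why: The Seyferth–Gilbert homologation in its Ohira–Bestmann form acts on the open hydroxy-aldehyde tautomer of the lactol under mild carbonate conditions and turns the former carboxyl carbon into a terminal alkyne without touching the quaternary carbinol.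

Step 5
Reactants: 6 (3R)-3-methylpent-4-yne-1,3-diol
Product: 7 (3R)-5-[(tert-butyldimethylsilyl)oxy]-3-methylpent-1-yn-3-ol
Conditions: TBSCl (1.05 equiv), imidazole, CH2Cl2, 0 °C
Reagents that add atoms: tert-butyldimethylsilyl chloride, CC(C)(C)[Si](C)(C)Cl
Why: Silylation is selective for the primary hydroxyl over the hindered tertiary propargylic one, which has to stay free for the later C–O coupling.

Step 6
Reactants: 8 4-methoxy-2-methylaniline
Product: 9 2-iodo-4-methoxy-6-methylaniline
Conditions: N-iodosuccinimide, MeCN, 0 °C, dark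
Reagents that add atoms: N-iodosuccinimide, O=C1CCC(=O)N1I
Why: Electrophilic aromatic iodination is directed by the amino group to its only free ortho position, the para position and the other ortho position being occupied by methoxy and methyl.

Step 7
Reactants: 9 2-iodo-4-methoxy-6-methylaniline
Product: 11 2-bromo-1-iodo-5-methoxy-3-methylbenzene, via arenediazonium bromide 10 (not isolated)
Conditions: NaNO2, aq. HBr, 0 °C; then CuBr, aq. HBr, 0 to 60 °C
Reagents that add atoms: hydrogen bromide, Br
Why: Sandmeyer bromination replaces the diazonium group by bromine at the future C8a, giving a dihalide whose two halogens differ sharply in reactivity towards zerovalent palladium.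

Step 8
Reactants: 7 (3R)-5-[(tert-butyldimethylsilyl)oxy]-3-methylpent-1-yn-3-ol; 11 2-bromo-1-iodo-5-methoxy-3-methylbenzene
Product: 12 (3R)-1-(2-bromo-5-methoxy-3-methylphenyl)-5-[(tert-butyldimethylsilyl)oxy]-3-methylpent-1-yn-3-ol
Conditions: PdCl2(PPh3)2 (2 mol%), CuI (4 mol%), Et3N, THF, rt
Reagents that add atoms: none
Why: Sonogashira coupling should occur at the C–I bond only, since oxidative addition to an aryl iodide is far faster than to the flanked aryl bromide at room temperature, and the free tertiary alcohol is tolerated.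

Step 9
Reactants: 12 (3R)-1-(2-bromo-5-methoxy-3-methylphenyl)-5-[(tert-butyldimethylsilyl)oxy]-3-methylpent-1-yn-3-ol
Product: 13 (1Z,3R)-1-(2-bromo-5-methoxy-3-methylphenyl)-5-[(tert-butyldimethylsilyl)oxy]-3-methylpent-1-en-3-ol
Conditions: H2 (1 atm), Pd/CaCO3 poisoned with Pb(OAc)2, quinoline, EtOAc, rt
Reagents that add atoms: none
Why: Lindlar semihydrogenation adds hydrogen syn to give the Z-alkene that brings the carbinol oxygen within reach of the bromide, and the poisoned catalyst leaves the aryl bromide and the new alkene alone.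

Step 10
Reactants: 13 (1Z,3R)-1-(2-bromo-5-methoxy-3-methylphenyl)-5-[(tert-butyldimethylsilyl)oxy]-3-methylpent-1-en-3-ol
Product: 14 tert-butyl{2-[(2R)-6-methoxy-2,8-dimethyl-2H-chromen-2-yl]ethoxy}dimethylsilane
Conditions: Pd(OAc)2 (5 mol%), 2-(di-tert-butylphosphino)-1,1'-binaphthyl (6 mol%), Cs2CO3, toluene, 70 °C, dark
Reagents that add atoms: none
Why: Intramolecular Buchwald–Hartwig etherification forms the O1–C8a bond and closes the pyran ring; the tertiary alkoxide has no hydrogen on its carbinol carbon for β-hydride elimination, and because the carbinol C–O bond is never broken the citramalate configuration is carried over as (R) at C2.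

Step 11
Reactants: 14 tert-butyl{2-[(2R)-6-methoxy-2,8-dimethyl-2H-chromen-2-yl]ethoxy}dimethylsilane
Product: 15 2-[(2R)-6-methoxy-2,8-dimethyl-2H-chromen-2-yl]ethan-1-ol
Conditions: Bu4NF, THF, 0 °C to rt
Reagents that add atoms: none
Why: Fluoride-induced desilylation cleaves only the Si–O bond; the chromene and the aryl ethers are inert.

Step 12
Reactants: 15 2-[(2R)-6-methoxy-2,8-dimethyl-2H-chromen-2-yl]ethan-1-ol
Product: 16 [(2R)-6-methoxy-2,8-dimethyl-2H-chromen-2-yl]acetaldehyde
Conditions: Dess–Martin periodinane, NaHCO3, CH2Cl2, 0 °C to rt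
Reagents that add atoms: none
Why: Buffered Dess–Martin oxidation gives the β-aryloxy aldehyde under non-basic conditions that avoid β-elimination of the phenoxide; the aldehyde is used without storage.

Step 13
Reactants: 17 5-chloropent-1-yne
Product: 18 5-iodopent-1-yne
Conditions: NaI, acetone, reflux
Reagents that add atoms: sodium iodide, [Na+].[I-]
Why: Finkelstein halide exchange, driven by precipitation of NaCl, gives the more reactive primary iodide.

Step 14
Reactants: 18 5-iodopent-1-yne; 19 ethyl propanoate
Product: 21 ethyl 2-methylhept-6-ynoate (racemic), via lithium enolate 20 (not isolated)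
Conditions: LiN(i-Pr)2, THF, −78 °C; then 18, DMPU, −78 to 0 °C
Reagents that add atoms: none
Why: SN2 alkylation of the lithium ester enolate by a primary iodide is faster than proton transfer from the terminal alkyne; the new centre is formed racemic, which does not matter because it is erased in step 19.

Step 15
Reactants: 21 ethyl 2-methylhept-6-ynoate
Product: 22 2-methylhept-6-yn-1-ol (racemic)
Conditions: LiAlH4, Et2O, 0 °C
Reagents that add atoms: none
Why: Hydride reduction of the ester gives the primary alcohol and does not touch the isolated terminal alkyne.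

Step 16
Reactants: 22 2-methylhept-6-yn-1-ol
Product: 24 (6E)-7-iodo-2,6-dimethylhept-6-en-1-ol (racemic), via alkenylalane 23 (not isolated)
Conditions: Me3Al (3 equiv), Cp2ZrCl2 (0.25 equiv), CH2Cl2, 0 °C to rt; then I2, THF, −30 to 0 °C
Reagents that add atoms: trimethylaluminium, C[Al](C)C; iodine, II
Why: Zirconium-catalysed Negishi carboalumination adds methyl and aluminium syn and regioselectively across the terminal alkyne of the aluminium alkoxide, and iodinolysis of the alkenylalane with retention fixes the E geometry of the trisubstituted alkene.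

Step 17
Reactants: 16 [(2R)-6-methoxy-2,8-dimethyl-2H-chromen-2-yl]acetaldehyde; 24 (6E)-7-iodo-2,6-dimethylhept-6-en-1-ol (1.5 equiv)
Product: 25 (3E)-1-[(2R)-6-methoxy-2,8-dimethyl-2H-chromen-2-yl]-4,8-dimethylnon-3-ene-2,9-diol (epimer mixture at C2 and C8)
Conditions: CrCl2 (4 equiv), NiCl2 (2 mol%), DMF, rt
Reagents that add atoms: none
Why: In the Nozaki–Hiyama–Kishi coupling the alkenylchromium species adds to the aldehyde with retention of alkene geometry, is too weakly basic to enolise the β-aryloxy aldehyde or to be quenched by the free hydroxyl, and the new carbinol configuration is irrelevant because it is oxidised next.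

Step 18
Reactants: 25 (3E)-1-[(2R)-6-methoxy-2,8-dimethyl-2H-chromen-2-yl]-4,8-dimethylnon-3-ene-2,9-diol
Product: 26 (6E)-9-[(2R)-6-methoxy-2,8-dimethyl-2H-chromen-2-yl]-2,6-dimethyl-8-oxonon-6-enal (both C2 epimers)
Conditions: Dess–Martin periodinane (3 equiv), NaHCO3, CH2Cl2, 0 °C to rt
Reagents that add atoms: none
Why: Dess–Martin oxidation converts the allylic and the primary alcohol in one operation under buffered conditions, giving the E-enone and the α-methyl aldehyde without isomerising the alkene or opening the chromene.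

Step 19
Reactants: 26 (6E)-9-[(2R)-6-methoxy-2,8-dimethyl-2H-chromen-2-yl]-2,6-dimethyl-8-oxonon-6-enal
Product: 28 (1S,2S)-2-{3-[(2R)-6-methoxy-2,8-dimethyl-2H-chromen-2-yl]-2-oxopropyl}-1,2-dimethylcyclopentane-1-carbaldehyde, via catalyst-bound enamine 27 (not isolated)
Conditions: 1-(trans-2-aminocyclohexyl)-3-[3,5-bis(trifluoromethyl)phenyl]thiourea (20 mol%, enantiomer chosen to give 28), PhCO2H (20 mol%), toluene, rt to 40 °C, dark
Reagents that add atoms: none
Why: Proposed new method: the primary amine of the catalyst should condense with the aldehyde of 26 to the trisubstituted enamine 27, in which the stereolabile methyl-bearing carbon has become planar, while the thiourea N–H pair binds the enone oxygen; the enamine carbon then adds to the methyl-bearing β-carbon of the E-enone and hydrolysis of the resulting imine releases 28 and the catalyst. The closest known reaction types are the amine-catalysed intramolecular Michael addition of formyl enones to cyclopentanes and the primary amine–thiourea Michael addition of α-branched aldehydes; neither has been shown to join two fully substituted carbons on a β,β-disubstituted enone. The cyclopentane closes in the 5-exo-trig mode, the three-methylene tether making up for the low reactivity of both partners. The cis relation of the two new quaternary centres is controlled by the bifunctional catalyst, which holds the CH=N terminus and the enone C=O on the same side of the forming ring so that both methyl groups end up on the opposite face, and the absolute (1S,2S) sense is controlled by the trans-cyclohexanediamine backbone, which leaves one enamine face open. The step needs Michael closure to be faster than aldol closure onto the ketone and than β-elimination of the aryloxy group: the aldehyde is the only carbonyl that condenses readily with the amine, the E-enone points its β-carbon at the enamine five atoms away, and the weakly acidic medium suppresses enolate formation next to the chromene. Because the aldehyde carbon of 28 is quaternary, the product cannot epimerise.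

Step 20
Reactants: 28 (1S,2S)-2-{3-[(2R)-6-methoxy-2,8-dimethyl-2H-chromen-2-yl]-2-oxopropyl}-1,2-dimethylcyclopentane-1-carbaldehyde; 29 2-methylbut-3-yn-2-ol
Product: 30 1-[(1S,2S)-2-(1,4-dihydroxy-4-methylpent-2-yn-1-yl)-1,2-dimethylcyclopentyl]-3-[(2R)-6-methoxy-2,8-dimethyl-2H-chromen-2-yl]propan-2-one (both carbinol epimers)
Conditions: Zn(OTf)2 (1.5 equiv), Et3N (1.6 equiv), toluene, rt to 40 °C
Reagents that add atoms: none
Why: Zinc acetylide addition under Carreira alkynylation conditions (run without a chiral ligand) is selective for aldehydes over ketones, is well suited to α-quaternary aldehydes and to this alkyne, and gives two carbinol epimers that converge on oxidation.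

Step 21
Reactants: 30 1-[(1S,2S)-2-(1,4-dihydroxy-4-methylpent-2-yn-1-yl)-1,2-dimethylcyclopentyl]-3-[(2R)-6-methoxy-2,8-dimethyl-2H-chromen-2-yl]propan-2-one
Product: 31 1-[(1S,2S)-2-(4-hydroxy-4-methylpent-2-ynoyl)-1,2-dimethylcyclopentyl]-3-[(2R)-6-methoxy-2,8-dimethyl-2H-chromen-2-yl]propan-2-one
Conditions: Dess–Martin periodinane, NaHCO3, CH2Cl2, 0 °C
Reagents that add atoms: none
Why: Dess–Martin oxidation of the secondary propargylic alcohol gives the ynone, the tertiary hydroxyl being inert and the non-basic medium sparing the β-aryloxy ketone.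

Step 22
Reactants: 31 1-[(1S,2S)-2-(4-hydroxy-4-methylpent-2-ynoyl)-1,2-dimethylcyclopentyl]-3-[(2R)-6-methoxy-2,8-dimethyl-2H-chromen-2-yl]propan-2-one
Product: 32 (2Z)-4-hydroxy-1-[(1S,2S)-2-{3-[(2R)-6-methoxy-2,8-dimethyl-2H-chromen-2-yl]-2-oxopropyl}-1,2-dimethylcyclopentyl]-4-methylpent-2-en-1-one (CNP0137762.2)
Conditions: H2 (1 atm), Pd/CaCO3 poisoned with Pb(OAc)2, quinoline, EtOAc, 0 °C, stopped after one equivalent of H2
Reagents that add atoms: none
Why: Lindlar semihydrogenation delivers hydrogen syn to the ynone to give the Z-enone, the conjugated alkyne being reduced much faster than the disubstituted chromene double bond.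

**Compound list**

1 | (R)-citramalic acid | OC(=O)[C@@](C)(CC(=O)O)O | starting material
2 | 2-[(4R)-2,2,4-trimethyl-5-oxo-1,3-dioxolan-4-yl]acetic acid | CC1(C)OC(=O)[C@@](C)(CC(=O)O)O1 | intermediate
3 | (5R)-5-(2-hydroxyethyl)-2,2,5-trimethyl-1,3-dioxolan-4-one | CC1(C)OC(=O)[C@@](C)(CCO)O1 | intermediate
4 | (3R)-3-hydroxy-3-methyloxolan-2-one | O=C1OCC[C@@]1(C)O | intermediate
5 | (3R)-3-methyloxolane-2,3-diol | OC1OCC[C@@]1(C)O | intermediate
6 | (3R)-3-methylpent-4-yne-1,3-diol | C#C[C@@](C)(CCO)O | intermediate
7 | (3R)-5-[(tert-butyldimethylsilyl)oxy]-3-methylpent-1-yn-3-ol | C#C[C@@](C)(CCO[Si](C)(C)C(C)(C)C)O | intermediate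
8 | 4-methoxy-2-methylaniline | COc1ccc(N)c(C)c1 | starting material
9 | 2-iodo-4-methoxy-6-methylaniline | COc1cc(C)c(N)c(I)c1 | intermediate
10 | 2-iodo-4-methoxy-6-methylbenzenediazonium bromide | COc1cc(C)c([N+]#N)c(I)c1.[Br-] | intermediate
11 | 2-bromo-1-iodo-5-methoxy-3-methylbenzene | COc1cc(C)c(Br)c(I)c1 | intermediate
12 | (3R)-1-(2-bromo-5-methoxy-3-methylphenyl)-5-[(tert-butyldimethylsilyl)oxy]-3-methylpent-1-yn-3-ol | COc1cc(C)c(Br)c(c1)C#C[C@@](C)(CCO[Si](C)(C)C(C)(C)C)O | intermediate
13 | (1Z,3R)-1-(2-bromo-5-methoxy-3-methylphenyl)-5-[(tert-butyldimethylsilyl)oxy]-3-methylpent-1-en-3-ol | COc1cc(C)c(Br)c(c1)/C=C\[C@@](C)(CCO[Si](C)(C)C(C)(C)C)O | intermediate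
14 | tert-butyl{2-[(2R)-6-methoxy-2,8-dimethyl-2H-chromen-2-yl]ethoxy}dimethylsilane | COc1cc(C)c2c(c1)C=C[C@@](C)(CCO[Si](C)(C)C(C)(C)C)O2 | intermediate
15 | 2-[(2R)-6-methoxy-2,8-dimethyl-2H-chromen-2-yl]ethan-1-ol | COc1cc(C)c2c(c1)C=C[C@@](C)(CCO)O2 | intermediate
16 | [(2R)-6-methoxy-2,8-dimethyl-2H-chromen-2-yl]acetaldehyde | COc1cc(C)c2c(c1)C=C[C@@](C)(CC=O)O2 | intermediate
17 | 5-chloropent-1-yne | C#CCCCCl | starting material
18 | 5-iodopent-1-yne | C#CCCCI | intermediate
19 | ethyl propanoate | CCOC(=O)CC | starting material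
20 | lithium enolate of ethyl propanoate | CC=C(OCC)O[Li] | intermediate
21 | ethyl 2-methylhept-6-ynoate (racemic) | CCOC(=O)C(C)CCCC#C | intermediate
22 | 2-methylhept-6-yn-1-ol (racemic) | OCC(C)CCCC#C | intermediate
23 | dimethyl{(1E)-7-[(dimethylalumanyl)oxy]-2,6-dimethylhept-1-en-1-yl}alumane | C[Al](C)/C=C(\C)CCCC(C)CO[Al](C)C | intermediate
24 | (6E)-7-iodo-2,6-dimethylhept-6-en-1-ol (racemic) | I/C=C(\C)CCCC(C)CO | intermediate
25 | (3E)-1-[(2R)-6-methoxy-2,8-dimethyl-2H-chromen-2-yl]-4,8-dimethylnon-3-ene-2,9-diol | COc1cc(C)c2c(c1)C=C[C@@](C)(CC(O)/C=C(\C)CCCC(C)CO)O2 | intermediate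
26 | (6E)-9-[(2R)-6-methoxy-2,8-dimethyl-2H-chromen-2-yl]-2,6-dimethyl-8-oxonon-6-enal | COc1cc(C)c2c(c1)C=C[C@@](C)(CC(=O)/C=C(\C)CCCC(C)C=O)O2 | intermediate
27 | (6E)-1-{[trans-2-({[3,5-bis(trifluoromethyl)phenyl]carbamothioyl}amino)cyclohexyl]amino}-9-[(2R)-6-methoxy-2,8-dimethyl-2H-chromen-2-yl]-2,6-dimethylnona-1,6-dien-8-one (catalyst stereocentres left unspecified in the SMILES) | COc1cc(C)c2c(c1)C=C[C@@](C)(CC(=O)/C=C(\C)CCCC(C)=CNC1CCCCC1NC(=S)Nc1cc(cc(c1)C(F)(F)F)C(F)(F)F)O2 | intermediate
28 | (1S,2S)-2-{3-[(2R)-6-methoxy-2,8-dimethyl-2H-chromen-2-yl]-2-oxopropyl}-1,2-dimethylcyclopentane-1-carbaldehyde | COc1cc(C)c2c(c1)C=C[C@@](C)(CC(=O)C[C@]1(C)CCC[C@]1(C)C=O)O2 | intermediate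
29 | 2-methylbut-3-yn-2-ol | C#CC(C)(C)O | starting material
30 | 1-[(1S,2S)-2-(1,4-dihydroxy-4-methylpent-2-yn-1-yl)-1,2-dimethylcyclopentyl]-3-[(2R)-6-methoxy-2,8-dimethyl-2H-chromen-2-yl]propan-2-one | COc1cc(C)c2c(c1)C=C[C@@](C)(CC(=O)C[C@]1(C)CCC[C@]1(C)C(O)C#CC(C)(C)O)O2 | intermediate
31 | 1-[(1S,2S)-2-(4-hydroxy-4-methylpent-2-ynoyl)-1,2-dimethylcyclopentyl]-3-[(2R)-6-methoxy-2,8-dimethyl-2H-chromen-2-yl]propan-2-one | COc1cc(C)c2c(c1)C=C[C@@](C)(CC(=O)C[C@]1(C)CCC[C@]1(C)C(=O)C#CC(C)(C)O)O2 | intermediate
32 | (2Z)-4-hydroxy-1-[(1S,2S)-2-{3-[(2R)-6-methoxy-2,8-dimethyl-2H-chromen-2-yl]-2-oxopropyl}-1,2-dimethylcyclopentyl]-4-methylpent-2-en-1-one | COc1cc(C)c2c(c1)C=C[C@@](C)(CC(=O)C[C@]1(C)CCC[C@]1(C)C(=O)/C=C\C(C)(C)O)O2 | target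

**Step count**

Total: 22 steps. Longest linear sequence: 16 steps (steps 1–5, 8–12 and 17–22, from (R)-citramalic acid).

**Steps most likely to fail**

1. Step 19 (proposed new method). The closure may stall because a trisubstituted enamine and a β,β-disubstituted enone have to meet at two fully substituted carbons. The 1,5-keto aldehyde formed may go on to close a six-membered aldol ring. The chromene may open by β-elimination of the phenoxide, or the catalyst may discriminate the faces poorly. The fallback makes the same ring bond by an intramolecular Mukaiyama–Michael addition, a known way to join two fully substituted carbons. It sets out from 24 and 16. Dess–Martin oxidation of 24 would give (6E)-7-iodo-2,6-dimethylhept-6-enal F1, and TBSOTf/Et3N would convert it into the silyl enol ether tert-butyl{[(6E)-7-iodo-2,6-dimethylhepta-1,6-dien-1-yl]oxy}dimethylsilane F2. CrCl2/NiCl2 coupling of F2 with 16 would give (3E)-9-[(tert-butyldimethylsilyl)oxy]-1-[(2R)-6-methoxy-2,8-dimethyl-2H-chromen-2-yl]-4,8-dimethylnona-3,8-dien-2-ol F3. MnO2 would oxidise the allylic alcohol to (3E)-9-[(tert-butyldimethylsilyl)oxy]-1-[(2R)-6-methoxy-2,8-dimethyl-2H-chromen-2-yl]-4,8-dimethylnona-3,8-dien-2-one F4. Catalytic Tf2NH in CH2Cl2 at −78 °C (silyl triflimide catalysis) would then close the ring, and aqueous work-up would remove silicon. The route is rejoined at 28, which would have to be separated from its ring diastereomers, because only the remote chromene centre can bias this closure.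

2. Step 10. Oxidative addition at the doubly ortho-substituted bromide or C–O reductive elimination may be slow, so that hydrodebromination or Heck-type reactions of the cis-alkene take over. The chromene may also lose configurational purity through reversible electrocyclic ring-opening at the reaction temperature. The fallback closes the ring at the chroman level, where this etherification is best established, and introduces the double bond afterwards. It sets out from 12. Hydrogenation over Pt/C (H2, EtOAc), which saturates the alkyne and leaves the aryl bromide, would give (3S)-1-(2-bromo-5-methoxy-3-methylphenyl)-5-[(tert-butyldimethylsilyl)oxy]-3-methylpentan-3-ol F5; the descriptor changes only because the ranking of the two chains changes. The same Pd(OAc)2/phosphine/Cs2CO3 conditions would give tert-butyl{2-[(2S)-6-methoxy-2,8-dimethyl-3,4-dihydro-2H-chromen-2-yl]ethoxy}dimethylsilane F6. DDQ in dioxane at 80 °C would then dehydrogenate C3–C4 by benzylic hydride abstraction and return the route to 14.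

3. Step 22. The ynone may be over-reduced to the saturated ketone, the chromene double bond may be hydrogenated, or the Z-enone may isomerise to E on the catalyst. The fallback brings the Z-alkene in preformed and needs no hydrogenation in the presence of the chromene. It sets out from 28 and 29 and bypasses steps 20 and 21 as well. N-iodosuccinimide with catalytic AgNO3 would convert 29 into 4-iodo-2-methylbut-3-yn-2-ol F7. Diimide reduction (2-nitrobenzenesulfonohydrazide, Et3N) would give (3Z)-4-iodo-2-methylbut-3-en-2-ol F8. CrCl2/NiCl2 coupling of F8 with 28, selective for the aldehyde over the ketone, would give 1-[(1S,2S)-2-[(2Z)-1,4-dihydroxy-4-methylpent-2-en-1-yl]-1,2-dimethylcyclopentyl]-3-[(2R)-6-methoxy-2,8-dimethyl-2H-chromen-2-yl]propan-2-one F9. Buffered Dess–Martin oxidation of the secondary allylic alcohol returns the route at 32.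

**Further compounds**

F1 | step 19 | (6E)-7-iodo-2,6-dimethylhept-6-enal | I/C=C(\C)CCCC(C)C=O
F2 | step 19 | tert-butyl{[(6E)-7-iodo-2,6-dimethylhepta-1,6-dien-1-yl]oxy}dimethylsilane | I/C=C(\C)CCCC(C)=CO[Si](C)(C)C(C)(C)C
F3 | step 19 | (3E)-9-[(tert-butyldimethylsilyl)oxy]-1-[(2R)-6-methoxy-2,8-dimethyl-2H-chromen-2-yl]-4,8-dimethylnona-3,8-dien-2-ol | COc1cc(C)c2c(c1)C=C[C@@](C)(CC(O)/C=C(\C)CCCC(C)=CO[Si](C)(C)C(C)(C)C)O2
F4 | step 19 | (3E)-9-[(tert-butyldimethylsilyl)oxy]-1-[(2R)-6-methoxy-2,8-dimethyl-2H-chromen-2-yl]-4,8-dimethylnona-3,8-dien-2-one | COc1cc(C)c2c(c1)C=C[C@@](C)(CC(=O)/C=C(\C)CCCC(C)=CO[Si](C)(C)C(C)(C)C)O2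
F5 | step 10 | (3S)-1-(2-bromo-5-methoxy-3-methylphenyl)-5-[(tert-butyldimethylsilyl)oxy]-3-methylpentan-3-ol | COc1cc(C)c(Br)c(c1)CC[C@@](C)(CCO[Si](C)(C)C(C)(C)C)O
F6 | step 10 | tert-butyl{2-[(2S)-6-methoxy-2,8-dimethyl-3,4-dihydro-2H-chromen-2-yl]ethoxy}dimethylsilane | COc1cc(C)c2c(c1)CC[C@@](C)(CCO[Si](C)(C)C(C)(C)C)O2
F7 | step 22 | 4-iodo-2-methylbut-3-yn-2-ol | CC(C)(O)C#CI
F8 | step 22 | (3Z)-4-iodo-2-methylbut-3-en-2-ol | CC(C)(O)/C=C\I
F9 | step 22 | 1-[(1S,2S)-2-[(2Z)-1,4-dihydroxy-4-methylpent-2-en-1-yl]-1,2-dimethylcyclopentyl]-3-[(2R)-6-methoxy-2,8-dimethyl-2H-chromen-2-yl]propan-2-one | COc1cc(C)c2c(c1)C=C[C@@](C)(CC(=O)C[C@]1(C)CCC[C@]1(C)C(O)/C=C\C(C)(C)O)O2
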